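## Structural features

Compound 18 is a spiro[5.5]undecane of the chamigrane type. Ring A (C6–C11) is a cyclohexene with the C7=C8 alkene, a methyl on C7, a gem-dimethyl group on C11 and a secondary bromide on C10; ring B (C6, C1–C5) is a cyclohexane; the rings share only the quaternary carbon C6. C6 is bonded to the fully substituted C11 and to the substituted alkene carbon C7, so the spiro centre and C11 are vicinal quaternary carbons. There are four stereocentres: C10 (S) in ring A, the spiro carbon C6 (R), and the contiguous pair C2 (R, CHBr) and C3 (R, methyl carbinol) in ring B; C10 is 1,3 to C6 through C11, and C6 is 1,3 to C2 through C1. The fragile groups are the neopentyl C10 bromide (hard to make by substitution, open to elimination or 1,3-closure when a carbanion sits at C6 or C8), the tertiary β-bromo alcohol (epoxide with base, alkene with reductants) and the acid-sensitive trisubstituted alkene. The real difficulty is the congested C6, which must be built next to C11 in a defined relation to the remote C10, and then the trans C2/C3 array, which must also be related to C6. In the ring B chair that keeps C11 equatorial and C7 axial, the C2 bromine and the C3 hydroxyl are both equatorial and the C3 methyl is axial. This C2(Br)–C3(OH)(CH3) unit is what the key step exploits: a bromine-bearing carbanion at C2 adding to a C3 methyl ketone forms C2–C3, the last bond of ring B, and both stereocentres at once.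

## Logic of the disconnections

18 ⇒ 16 (through 17). The C2–C3 bond of ring B is cut. C2 carries bromine and C3 a methyl carbinol, so the polarity maps onto a bromine-stabilised carbanion and a methyl ketone. One ring, one C–C bond and two stereocentres disappear, leaving a monocyclic precursor with only C6 and C10 stereogenic. The forward step must make the carbanion from a CHBr2 group without touching the C10 bromide or the ketone, stop at the bromohydrin, and pass through one chair.

16 ⇒ 15 ⇒ 14. The C3–CH3 bond is cut, and the amide C–N bond is traced back to an ester. A free methyl ketone cannot be present while the aldehyde arm is homologated and turned into CHBr2: it would react with the ylide and with the bromophosphonium reagent, and a keto aldehyde would aldolise. C3 is therefore carried at the acid oxidation level and the ketone is unveiled last, which avoids a protecting group. The methyl addition must stop at the ketone and leave three C–Br bonds alone.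

14 ⇒ 13. The two C2–Br bonds are traced to an aldehyde oxygen. An aldehyde is the direct precursor of a 1,1-dibromide, and at this stage the only other carbonyl is an ester. The forward step must exchange oxygen for two bromines without adding to the ring alkene.

13 ⇒ 10 + 11 (through 12). The C1–C2 bond is cut. This puts the formyl group directly on C6, which is what enolate chemistry at C6 needs, and makes C2 a one-carbon reagent. The forward step is an olefination of an aldehyde flanked by two fully substituted carbons, with the ester as spectator.

10 ⇒ 8 + 9. The C6–C5 bond is cut. It is the one bond to the spiro centre that a conjugate addition of the aldehyde's extended enolate can make, and it turns the quaternary centre into a planar carbon whose faces are distinguished by C10. Both rings' link and the C6 configuration are thereby traced to the single C–Br stereocentre. The forward step needs α-attack of a hindered dienolate, anti to bromine, without loss of bromide.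

8 ⇒ 6 ⇒ 5 (through 7). Only functional groups change: aldehyde to alcohol to acetate. The conjugated aldehyde is chosen because it is the thermodynamic sink of all double-bond isomers and has no stereocentre other than C10. The forward steps must oxidise and isomerise without base strong enough to expel bromide.

5 ⇒ 3 (through 4). The C6–C11 bond of ring A is cut. Ring A is a cyclised geranyl unit, and cutting between the gem-dimethyl carbon and C6 returns an acyclic diene that already carries the bromine. The forward ionisation must proceed with participation of the neighbouring bromine so that C10 keeps its configuration, and must close the six-membered ring.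

3 ⇒ 2 ⇒ 1. The C10–Br bond is traced to an epoxide C–O bond, and the epoxide to the distal alkene of 1. This places the origin of all absolute configuration in one catalytic asymmetric epoxidation. The forward steps need site selection between two trisubstituted alkenes and delivery of bromide to the secondary epoxide carbon with inversion.

## Other disconnections considered

Alternative 1: The cut is in ring A, at C8–C9 and C10–Br. In the forward step the α-bromo-β-keto ester A2, bound to a chiral magnesium Lewis acid, would give a C8 radical that adds to the terminal alkene carbon C9 in the 6-endo mode. The C10 radical would then take bromine from a second molecule of A2, giving the ring A keto ester A1.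
- In its favour: the C10 stereocentre and the C–Br bond are made in the ring-forming step under catalyst control, with no cationic cyclisation and no regiochemical question about where bromide enters. On C10 this is the better plan; the chosen route needs three steps (1–3) for the same centre. The C7 ketone of A1 would also let the C7 methyl alkene be placed regiospecifically.
- Against it: in A1 ring B is symmetric, so C6 is not yet stereogenic. It becomes so only when C2 is distinguished from C4, with nothing but the remote C10 bromide to guide the choice of methylene and face. The vicinal quaternary pair C6/C11 must still be assembled in A2. After the key step A1 needs removal of the ester, conversion of the C7 ketone to the methyl alkene, ketal removal, bromination at C2 and methyl addition at C3, with the C10 bromide 1,3 to the enolisable C8 throughout.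
- Comparison: structurally it solves ring A and leaves C6, C2 and C3 open; the chosen plan derives those three from C10 in two substrate-controlled events. Mechanistically its key step rests on a known reaction type, whereas step 11 does not. In step count it is no shorter.

Alternative 2: The cut is C6–C7. In the forward step a zerovalent palladium catalyst would insert into the alkenyl C–Br bond of the phenol A4; the phenoxide would attack through its para carbon, and reductive elimination would close ring A as the spirodienone A3.
- In its favour: the congested spiro carbon next to C11 is formed by an intramolecular reductive elimination, not by intermolecular attack on a hindered centre. On that bond it is the equal of, or better than, step 6 of the chosen route. A4 is also a flat, easily assembled precursor.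
- Against it: the C10 bromide must be introduced enantioselectively in A4 by separate means and must survive base and heat. A3 has two identical enone arms, so C6 is again not stereogenic, and the arms must be told apart under the influence of C10 and C7 only. Ring B then needs reduction of both alkenes, bromine at C2 and a methyl carbinol at C3.
- Comparison: it is strong on the C6–C7 bond and weak on stereochemistry; the chosen plan makes C6 stereogenic in the step that creates it. It is longer after the key step.

Alternative 3: The cuts are C6–C5 and C1=C2. In the forward step the enamine of aldehyde 8 (or of its isomer 7) would add through C6 to A6, and the methyl ketone would then condense on the formyl carbon to give the spiro enone A5.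
- In its favour: C6 is set by the same facial argument as in step 6, so on this centre it is the equal of the chosen plan. Ring B is closed in one operation from 8, and every later operation is of a known type: conjugate reduction with triflation of the enolate, methyl coupling, and bromohydrin formation on the resulting C2=C3 alkene. It is about two steps shorter from 8, so it is the better plan on step economy and on precedent.
- Against it: C2 and C3 are set only at the very end, by the face on which a bromonium ion forms on ring B, and the ring A alkene must stay untouched in that step.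
- Comparison: the chosen plan spends two more steps and accepts an untested ring closure. In return it creates C2 and C3 together in the ring-forming event through a single chair, with no electrophilic bromine near the ring A alkene. The sequence of Alternative 3 is kept as the fallback for step 11.

Key step: step 11

Remark 1: the descriptors of 16 (1R,5S) and 18 (2R,3R,6R,10S) were re-derived from their SMILES strings and agree; no structure needed correction. Target numbering (C1–C11) is used for atoms throughout.

Remark 2: the cation of step 3 is expected to lose a proton in three directions. The endocyclic isomer is drawn as 5; its exocyclic and tetrasubstituted double-bond isomers carry the same C–Br stereocentre and are carried along, because step 5 merges all of them into 8.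

Remark 3: the D-fructose-derived Shi ketone is taken to give the (R)-epoxide of a 2-methylalk-2-ene (spiro transition-state model); the enantiomeric ketone would be used if the sense were opposite.

## Route

Step 1
Reactants: 1 geranyl acetate, [(2E)-3,7-dimethylocta-2,6-dien-1-yl] acetate
Product: 2 [(2E)-5-[(2R)-3,3-dimethyloxiran-2-yl]-3-methylpent-2-en-1-yl] acetate
Conditions: D-fructose-derived Shi ketone (0.3 equiv), KHSO5 (Oxone), K2CO3, Bu4NHSO4, MeCN–(MeO)2CH2–aq. buffer (pH 10.5), 0 °C
Reagents that add atoms: potassium peroxymonosulfate, [K+].[O-]S(=O)(=O)OO
Why: Shi asymmetric epoxidation; the distal alkene is the more electron-rich one (the 2,3-alkene is deactivated by the allylic acetate), and the chiral dioxirane should deliver the (R)-epoxide, the only stereocentre in the route that is set by a reagent.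

Step 2
Reactants: 2 [(2E)-5-[(2R)-3,3-dimethyloxiran-2-yl]-3-methylpent-2-en-1-yl] acetate
Product: 3 (2E,6S)-6-bromo-7-hydroxy-3,7-dimethyloct-2-en-1-yl acetate
Conditions: Li2NiBr4 (THF solution), THF, 0 °C → rt; pH 7 buffer
Reagents that add atoms: dilithium tetrabromonickelate, [Li+].[Li+].[Ni+2].[Br-].[Br-].[Br-].[Br-]
Why: SN2-type opening of a trisubstituted epoxide by a soft bromide source (halohydrin formation); under nearly neutral aprotic conditions bromide should enter at the less substituted carbon with inversion, turning the (R)-epoxide carbon into the (S)-bromide that becomes C10.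

Step 3
Reactants: 3 (2E,6S)-6-bromo-7-hydroxy-3,7-dimethyloct-2-en-1-yl acetate
Product: 5 [(1R,5S)-5-bromo-2,6,6-trimethylcyclohex-2-en-1-yl]methyl acetate, via tertiary trifluoroacetate 4 (not isolated)
Conditions: (CF3CO)2O, pyridine, CH2Cl2, 0 °C; evaporate; (CF3)2CHOH, 0 °C → rt
Reagents that add atoms: none
Why: Acylation, then bromonium-ion-initiated cation–olefin cyclisation: the tertiary trifluoroacetate ionises in the ionising, weakly nucleophilic solvent with anchimeric help from the neighbouring bromine, the 2,3-alkene attacks the tertiary carbon through a chair with bromine equatorial, and the cyclohexyl cation loses a proton. The C–Br bond is never broken, so C10 stays S; the C1 centre of 5 is of no consequence.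

Step 4
Reactants: 5 [(1R,5S)-5-bromo-2,6,6-trimethylcyclohex-2-en-1-yl]methyl acetate
Product: 6 [(1R,5S)-5-bromo-2,6,6-trimethylcyclohex-2-en-1-yl]methanol
Conditions: K2CO3 (0.2 equiv), MeOH, 0 °C
Reagents that add atoms: none
Why: Base-catalysed transesterification of the acetate; the alkoxide is cis to the bromide and cannot reach its rear side, so no ether forms.

Step 5
Reactants: 6 [(1R,5S)-5-bromo-2,6,6-trimethylcyclohex-2-en-1-yl]methanol
Product: 8 (5S)-5-bromo-2,6,6-trimethylcyclohex-1-ene-1-carbaldehyde, via bromo-α-cyclocitral 7 (not isolated)
Conditions: Dess–Martin periodinane, NaHCO3, CH2Cl2, 0 °C → rt; aq. Na2S2O3/NaHCO3 wash; then DBU (0.2 equiv), CH2Cl2, rt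
Reagents that add atoms: none
Why: Dess–Martin oxidation followed by base-catalysed conjugation of the β,γ-unsaturated aldehyde; the conjugated aldehyde is the thermodynamic sink, which merges the alkene isomers of step 3 and removes the irrelevant C1 centre while C10 is untouched.

Step 6
Reactants: 8 (5S)-5-bromo-2,6,6-trimethylcyclohex-1-ene-1-carbaldehyde; 9 methyl acrylate
Product: 10 methyl 3-[(1R,5S)-5-bromo-1-formyl-2,6,6-trimethylcyclohex-2-en-1-yl]propanoate
Conditions: KOtBu (0.2 equiv), methyl acrylate (2 equiv), THF, −20 → 0 °C; AcOH quench
Reagents that add atoms: methyl acrylate 9, C=CC(=O)OC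
Why: Michael addition of the extended enolate at its α-carbon (deconjugative α-alkylation), forming C6–C5 and the quaternary centre. In the half-chair with bromine equatorial the face syn to bromine carries the pseudoaxial C11 methyl, and in the other half-chair it carries an axial bromine, so the acceptor should enter anti to bromine and set C6 from C10. The ester adduct has no enolisable position that can reach the aldehyde in a six-membered aldol.

Step 7
Reactants: 10 methyl 3-[(1R,5S)-5-bromo-1-formyl-2,6,6-trimethylcyclohex-2-en-1-yl]propanoate; 11 (methoxymethyl)triphenylphosphonium chloride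
Product: 13 methyl 3-[(1R,5S)-5-bromo-2,6,6-trimethyl-1-(2-oxoethyl)cyclohex-2-en-1-yl]propanoate, via methyl enol ether 12 (not isolated)
Conditions: Ph3P(CH2OMe)Cl, KN(SiMe3)2, THF, 0 °C; add 10, 0 °C → rt; then 2 M aq. HCl, THF, rt
Reagents that add atoms: (methoxymethyl)triphenylphosphonium chloride 11, [Cl-].COC[P+](c1ccccc1)(c1ccccc1)c1ccccc1; water, O
Why: Wittig methoxymethylenation and acid hydrolysis of the enol ether (one-carbon homologation, C1–C2); the small ylide tolerates the hindered aldehyde, the ester does not react at this temperature, and no stereocentre is involved.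

Step 8
Reactants: 13 methyl 3-[(1R,5S)-5-bromo-2,6,6-trimethyl-1-(2-oxoethyl)cyclohex-2-en-1-yl]propanoate
Product: 14 methyl 3-[(1R,5S)-5-bromo-1-(2,2-dibromoethyl)-2,6,6-trimethylcyclohex-2-en-1-yl]propanoate
Conditions: (PhO)3P, Br2, CH2Cl2, −78 °C; then 13, −78 → 0 °C
Reagents that add atoms: bromine, BrBr
Why: Deoxygenative gem-dibromination of an aldehyde with a preformed bromophosphonium bromide; the ester is inert, and no ketone is present, which is why C3 is still an ester at this stage.

Step 9
Reactants: 14 methyl 3-[(1R,5S)-5-bromo-1-(2,2-dibromoethyl)-2,6,6-trimethylcyclohex-2-en-1-yl]propanoate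
Product: 15 3-[(1R,5S)-5-bromo-1-(2,2-dibromoethyl)-2,6,6-trimethylcyclohex-2-en-1-yl]-N-methoxy-N-methylpropanamide
Conditions: MeONHMe·HCl, AlMe3, CH2Cl2, 0 °C → rt
Reagents that add atoms: N,O-dimethylhydroxylamine hydrochloride, Cl.CNOC
Why: Weinreb amide formation by aluminium amide aminolysis of a methyl ester; the reagent is neither basic nor reducing enough to affect the C–Br bonds.

Step 10
Reactants: 15 3-[(1R,5S)-5-bromo-1-(2,2-dibromoethyl)-2,6,6-trimethylcyclohex-2-en-1-yl]-N-methoxy-N-methylpropanamide
Product: 16 4-[(1R,5S)-5-bromo-1-(2,2-dibromoethyl)-2,6,6-trimethylcyclohex-2-en-1-yl]butan-2-one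
Conditions: MeMgBr, THF, −78 → 0 °C; aq. NH4Cl
Reagents that add atoms: methylmagnesium bromide, C[Mg]Br
Why: Weinreb ketone synthesis; the amide accepts one equivalent of the Grignard reagent only, and MeMgBr at low temperature should not exchange with or eliminate the alkyl bromides.

Step 11
Reactants: 16 4-[(1R,5S)-5-bromo-1-(2,2-dibromoethyl)-2,6,6-trimethylcyclohex-2-en-1-yl]butan-2-one
Product: 18 (2R,3R,6R,10S)-2,10-dibromo-3,7,11,11-tetramethylspiro[5.5]undec-7-en-3-ol, via α-bromoalkylsamarium 17 (not isolated)
Conditions: SmI2 (2.1 equiv, 0.1 M in THF, slow addition), THF, −20 °C → rt; aq. NH4Cl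
Reagents that add atoms: none
Why: Proposed new method: two single-electron transfers from divalent samarium cleave one C–Br bond of the geminal dibromide and give the α-bromoalkyl species 17 of trivalent samarium, which adds to the C3 carbonyl in a Barbier-type step. The closest known reactions are the SmI2-mediated halomethylation of ketones with dihalomethanes and halohydrin formation from α-haloalkyl lithium or magnesium carbenoids with carbonyl compounds; an intramolecular closure from a 1,1-dibromoalkyl ketone is not established. Ring B closes in the 6-exo-trig mode through a chair in which the spiro centre keeps C11 equatorial and C7 axial. At C2 the carbanion is configurationally labile, and the transition state with bromine equatorial should win because an axial bromine would be syn-axial to C7. At C3 the samarium-bound oxygen should take the equatorial site and the methyl the axial one, since the metal bridging C2 and oxygen is best placed on the outside of the forming ring; this gives the trans-diequatorial bromohydrin and is a prediction. The step needs reduction of CHBr2 in preference to the neopentyl C10 bromide, the alkene and the dialkyl ketone, which the much easier reduction of a 1,1-dibromide by SmI2 in THF without polar additive should secure. It also needs the β-bromo alkoxide to survive, which is secured by using two equivalents of SmI2 added slowly so that it never accumulates.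

## Compound list

1 | geranyl acetate, [(2E)-3,7-dimethylocta-2,6-dien-1-yl] acetate | CC(C)=CCC/C(C)=C/COC(C)=O | starting material
2 | [(2E)-5-[(2R)-3,3-dimethyloxiran-2-yl]-3-methylpent-2-en-1-yl] acetate | CC(=O)OC/C=C(\C)CC[C@H]1OC1(C)C | intermediate
3 | (2E,6S)-6-bromo-7-hydroxy-3,7-dimethyloct-2-en-1-yl acetate | CC(=O)OC/C=C(\C)CC[C@H](Br)C(C)(C)O | intermediate
4 | (2E,6S)-6-bromo-3,7-dimethyl-7-(trifluoroacetoxy)oct-2-en-1-yl acetate | CC(=O)OC/C=C(\C)CC[C@H](Br)C(C)(C)OC(=O)C(F)(F)F | intermediate (not isolated)
5 | [(1R,5S)-5-bromo-2,6,6-trimethylcyclohex-2-en-1-yl]methyl acetate | CC1=CC[C@H](Br)C(C)(C)[C@@H]1COC(C)=O | intermediate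
6 | [(1R,5S)-5-bromo-2,6,6-trimethylcyclohex-2-en-1-yl]methanol | CC1=CC[C@H](Br)C(C)(C)[C@@H]1CO | intermediate
7 | (1R,5S)-5-bromo-2,6,6-trimethylcyclohex-2-ene-1-carbaldehyde | CC1=CC[C@H](Br)C(C)(C)[C@@H]1C=O | intermediate (not isolated)
8 | (5S)-5-bromo-2,6,6-trimethylcyclohex-1-ene-1-carbaldehyde | O=CC1=C(C)CC[C@H](Br)C1(C)C | intermediate
9 | methyl acrylate (methyl prop-2-enoate) | C=CC(=O)OC | starting material
10 | methyl 3-[(1R,5S)-5-bromo-1-formyl-2,6,6-trimethylcyclohex-2-en-1-yl]propanoate | CC1=CC[C@H](Br)C(C)(C)[C@@]1(C=O)CCC(=O)OC | intermediate
11 | (methoxymethyl)triphenylphosphonium chloride | [Cl-].COC[P+](c1ccccc1)(c1ccccc1)c1ccccc1 | starting material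
12 | methyl 3-[(1R,5S)-5-bromo-1-(2-methoxyethenyl)-2,6,6-trimethylcyclohex-2-en-1-yl]propanoate (E/Z mixture at the enol ether) | CC1=CC[C@H](Br)C(C)(C)[C@@]1(C=COC)CCC(=O)OC | intermediate (not isolated)
13 | methyl 3-[(1R,5S)-5-bromo-2,6,6-trimethyl-1-(2-oxoethyl)cyclohex-2-en-1-yl]propanoate | CC1=CC[C@H](Br)C(C)(C)[C@@]1(CC=O)CCC(=O)OC | intermediate
14 | methyl 3-[(1R,5S)-5-bromo-1-(2,2-dibromoethyl)-2,6,6-trimethylcyclohex-2-en-1-yl]propanoate | CC1=CC[C@H](Br)C(C)(C)[C@@]1(CC(Br)Br)CCC(=O)OC | intermediate
15 | 3-[(1R,5S)-5-bromo-1-(2,2-dibromoethyl)-2,6,6-trimethylcyclohex-2-en-1-yl]-N-methoxy-N-methylpropanamide | CC1=CC[C@H](Br)C(C)(C)[C@@]1(CC(Br)Br)CCC(=O)N(C)OC | intermediate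
16 | 4-[(1R,5S)-5-bromo-1-(2,2-dibromoethyl)-2,6,6-trimethylcyclohex-2-en-1-yl]butan-2-one | CC1=CC[C@H](Br)C(C)(C)[C@@]1(CC(Br)Br)CCC(C)=O | intermediate
17 | {1-bromo-2-[(1R,5S)-5-bromo-2,6,6-trimethyl-1-(3-oxobutyl)cyclohex-2-en-1-yl]ethyl}samarium diiodide (configuration at the metal-bearing carbon not fixed) | CC1=CC[C@H](Br)C(C)(C)[C@@]1(CC(Br)[Sm](I)I)CCC(C)=O | intermediate (not isolated)
18 | (2R,3R,6R,10S)-2,10-dibromo-3,7,11,11-tetramethylspiro[5.5]undec-7-en-3-ol | CC1=CC[C@H](Br)C(C)(C)[C@@]12CC[C@@](C)(O)[C@H](Br)C2 | target

## Step count and least certain steps

Total step count: 11. Longest linear sequence: 11 steps (1 to 18); 9 and 11 are commercial and enter directly.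

Step 11 (key step, proposed new method). The most likely failure is decay of the α-haloalkyl metal species before it reaches the ketone, by a 1,2-hydride shift to a vinyl group or by protonation to the monobromide, because such carbenoids are short-lived. Further reduction of the β-bromo alkoxide with loss of the bromohydrin, and closure through the chair with axial oxygen (inverting C3), are the other risks, because the chair preference at C3 is only an estimate. The fallback uses known chemistry and closes ring B differently, setting out from 8.
- Robinson spiroannulation of 8 with methyl vinyl ketone A6 (pyrrolidine, then KOH/MeOH) would give (6R,10S)-10-bromo-7,11,11-trimethylspiro[5.5]undeca-1,7-dien-3-one F1, identical with A5.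
- Conjugate reduction with LiBH(s-Bu)3 and trapping of the C2=C3 enolate with PhNTf2 would give (6R,10S)-10-bromo-7,11,11-trimethylspiro[5.5]undeca-2,7-dien-3-yl trifluoromethanesulfonate F2.
- Negishi methylation (MeZnCl, Pd(PPh3)4, a zerovalent palladium catalyst) would give (6R,10S)-10-bromo-3,7,11,11-tetramethylspiro[5.5]undeca-2,7-diene F3.
- Bromohydrin formation with N-bromosuccinimide in aqueous THF (bromonium ion on the less hindered ring B alkene, water entering anti at the tertiary C3) comes back to the route at 18.

Step 2. The most likely failure is loss of regiocontrol: bromide delivered to the tertiary carbon, or Lewis-acid-triggered rearrangement of the epoxide, because the tertiary C–O bond is the weaker one once oxygen is strongly coordinated. The fallback sets out from 2.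
- Acid-catalysed hydration (cat. HClO4, THF–H2O; water enters at the tertiary carbon, the C–O bond at the stereocentre is kept) would give (2E,6R)-6,7-dihydroxy-3,7-dimethyloct-2-en-1-yl acetate F4.
- SOCl2/Et3N, then NaIO4 with catalytic RuCl3 (0 °C, short contact), would give the cyclic sulfate [(2E)-5-[(4R)-5,5-dimethyl-2,2-dioxo-1,3,2-dioxathiolan-4-yl]-3-methylpent-2-en-1-yl] acetate F5.
- LiBr in THF should open the sulfate at the secondary carbon with inversion to (2E,6S)-6-bromo-3,7-dimethyl-7-(sulfooxy)oct-2-en-1-yl acetate F6 (as its lithium salt).
- Hydrolysis of the tertiary sulfate (cat. H2SO4, one equivalent of water, THF) comes back to the route at 3.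

Step 3. The most likely failure is erosion of enantiopurity by transfer of Br+ from the bromonium ion to the alkene of a second molecule. Diversion of the cation (capture by trifluoroacetate or by the acetate carbonyl, or elimination) instead of ring closure is also likely, because the 2,3-alkene is deactivated by the allylic acetate. The fallback forms the ring first and the C–Br bond afterwards, setting out from 2.
- Lewis-acid epoxy-olefin cyclisation (ZrCl4, CH2Cl2, −78 °C) would give [(1S,5R)-5-hydroxy-2,6,6-trimethylcyclohex-2-en-1-yl]methyl acetate F7.
- Appel bromination (CBr4, PPh3) with inversion would give [(1S,5S)-5-bromo-2,6,6-trimethylcyclohex-2-en-1-yl]methyl acetate F8, the C1 epimer of 5.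
- Reductive removal of the acetate (i-Bu2AlH, −78 °C, chosen because an alkoxide trans to the bromide could displace it) would give [(1S,5S)-5-bromo-2,6,6-trimethylcyclohex-2-en-1-yl]methanol F9.
- The conditions of step 5 would pass through (1S,5S)-5-bromo-2,6,6-trimethylcyclohex-2-ene-1-carbaldehyde F10 and come back to the route at 8.
- The weak point of this fallback is the substitution at a neopentyl carbinol.

Step 6. The most likely failure is loss of bromide from the dienolate (1,3-closure onto the bromide-bearing carbon, or loss of HBr) or attack at the γ-carbon, outrunning alkylation at the congested α-carbon, which is flanked by the gem-dimethyl carbon and the methyl-bearing alkene carbon. Poor facial selectivity is the second risk, because the bias rests on one pseudoaxial methyl group. The fallback avoids the anionic nucleophile and sets out from 8.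
- Condensation with pyrrolidine (benzene, molecular sieves) would give the dienamine 1-{[(5S)-5-bromo-2,6,6-trimethylcyclohex-2-en-1-ylidene]methyl}pyrrolidine F11.
- Stork enamine Michael addition to 9 in methanol and hydrolysis (aq. AcOH/NaOAc) come back to the route at 10.

Step 8. The most likely failure is electrophilic attack on the trisubstituted ring alkene by the bromophosphonium reagent or by traces of Br2 or HBr, or partial loss of HBr to a 1-bromoalkene, because the reagent is a strong electrophile. The fallback sets out from 13.
- Condensation with N2H4·H2O (MeOH, 0 °C) would give the hydrazone methyl 3-[(1R,5S)-5-bromo-1-(2-hydrazinylideneethyl)-2,6,6-trimethylcyclohex-2-en-1-yl]propanoate F12.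
- Oxidative bromination with CuBr2/LiOtBu in THF, with loss of nitrogen, comes back to the route at 14.

## Further compounds

F1 | step 11 | (6R,10S)-10-bromo-7,11,11-trimethylspiro[5.5]undeca-1,7-dien-3-one | CC1=CC[C@H](Br)C(C)(C)[C@@]12CCC(=O)C=C2
F2 | step 11 | (6R,10S)-10-bromo-7,11,11-trimethylspiro[5.5]undeca-2,7-dien-3-yl trifluoromethanesulfonate | CC1=CC[C@H](Br)C(C)(C)[C@@]12CCC(OS(=O)(=O)C(F)(F)F)=CC2
F3 | step 11 | (6R,10S)-10-bromo-3,7,11,11-tetramethylspiro[5.5]undeca-2,7-diene | CC1=CC[C@H](Br)C(C)(C)[C@@]12CCC(C)=CC2
F4 | step 2 | (2E,6R)-6,7-dihydroxy-3,7-dimethyloct-2-en-1-yl acetate | CC(=O)OC/C=C(\C)CC[C@@H](O)C(C)(C)O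
F5 | step 2 | [(2E)-5-[(4R)-5,5-dimethyl-2,2-dioxo-1,3,2-dioxathiolan-4-yl]-3-methylpent-2-en-1-yl] acetate | CC(=O)OC/C=C(\C)CC[C@H]1OS(=O)(=O)OC1(C)C
F6 | step 2 | (2E,6S)-6-bromo-3,7-dimethyl-7-(sulfooxy)oct-2-en-1-yl acetate | CC(=O)OC/C=C(\C)CC[C@H](Br)C(C)(C)OS(=O)(=O)O
F7 | step 3 | [(1S,5R)-5-hydroxy-2,6,6-trimethylcyclohex-2-en-1-yl]methyl acetate | CC1=CC[C@@H](O)C(C)(C)[C@H]1COC(C)=O
F8 | step 3 | [(1S,5S)-5-bromo-2,6,6-trimethylcyclohex-2-en-1-yl]methyl acetate | CC1=CC[C@H](Br)C(C)(C)[C@H]1COC(C)=O
F9 | step 3 | [(1S,5S)-5-bromo-2,6,6-trimethylcyclohex-2-en-1-yl]methanol | CC1=CC[C@H](Br)C(C)(C)[C@H]1CO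
F10 | step 3 | (1S,5S)-5-bromo-2,6,6-trimethylcyclohex-2-ene-1-carbaldehyde | CC1=CC[C@H](Br)C(C)(C)[C@H]1C=O
F11 | step 6 | 1-{[(5S)-5-bromo-2,6,6-trimethylcyclohex-2-en-1-ylidene]methyl}pyrrolidine | CC1=CC[C@H](Br)C(C)(C)C1=CN2CCCC2
F12 | step 8 | methyl 3-[(1R,5S)-5-bromo-1-(2-hydrazinylideneethyl)-2,6,6-trimethylcyclohex-2-en-1-yl]propanoate | CC1=CC[C@H](Br)C(C)(C)[C@@]1(CC=NN)CCC(=O)OC
A1 | alternative 1 | tert-butyl (10R,12S)-12-bromo-13,13-dimethyl-9-oxo-1,4-dioxadispiro[4.2.5.2]pentadecane-10-carboxylate (target numbering 8R,10S; ring B as the C3 ethylene ketal) | O=C1[C@H](C(=O)OC(C)(C)C)C[C@H](Br)C(C)(C)C12CCC3(CC2)OCCO3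
A2 | alternative 1 | tert-butyl 2-bromo-3-[8-(2-methylbut-3-en-2-yl)-1,4-dioxaspiro[4.5]decan-8-yl]-3-oxopropanoate | C=CC(C)(C)C1(CCC2(CC1)OCCO2)C(=O)C(Br)C(=O)OC(C)(C)C
A3 | alternative 2 | (10S)-10-bromo-7,11,11-trimethylspiro[5.5]undeca-1,4,7-trien-3-one | CC1=CC[C@H](Br)C(C)(C)C12C=CC(=O)C=C2
A4 | alternative 2 | 4-[(3S,5Z)-3,6-dibromo-2-methylhept-5-en-2-yl]phenol | C/C(Br)=C/C[C@H](Br)C(C)(C)c1ccc(O)cc1
A5 | alternative 3 | (6R,10S)-10-bromo-7,11,11-trimethylspiro[5.5]undeca-1,7-dien-3-one | CC1=CC[C@H](Br)C(C)(C)[C@@]12CCC(=O)C=C2
A6 | alternative 3 | methyl vinyl ketone (but-3-en-2-one) | CC(=O)C=C
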